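**Retrosynthetic overview**
1. Feature: the central benzene ring (C4a, C5, C6, C7, C8, C8a; chroman-2-one numbering) is pentasubstituted. Oxygen sits on C7 and C8a on either side of the only ring C–H (C8), and the C5 methyl lies next to the carbon substituent on C6. This is the footprint of a 1,3-dioxygenated diene (C7–C8–C8a–C4a) on a but-2-ynone (C5, C6).
2. Late stage: remove the O-benzyl group, take off the pyranone O-methyl, and open the 2-pyranone ring to a C6 (dioxinonyl)acetyl group, a masked acylketene.
3. Key disconnection: C4a–C5, C6–C7 and O1–C2. This leads to an enantiopure 1-methoxy-1,3-bis(silyloxy)diene carrying C4 and the ester arm, and to a but-2-ynone bearing the dioxinone.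
4. The diene comes from a 3-arylglutaric anhydride by desymmetrising methanolysis (sets C4), malonate homologation and soft bis-silylation. The ynone comes from the dioxinone dienolate and the Weinreb amide of but-2-ynoic acid.
5. Ring order: central benzene ring, then the lactone ring in the same flask, then the 2-pyranone ring.

Key step: step 9

Assumption 1: the quinine-derived sulfonamide catalyst is taken to give the (R)-half-ester 6. The sense of induction is checked on the first batch, and the quinidine-derived pseudoenantiomer is used if the opposite half-ester forms.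
Assumption 2: compound 3 is drawn open-chain. It may crystallise as its ring-closed aldol isomer, and both forms should give 4 in step 2.

**Step 1**
Reactants: 1 4-(benzyloxy)benzaldehyde; 2 ethyl acetoacetate (2.1 equiv)
Product: 3 diethyl 2,4-diacetyl-3-[4-(benzyloxy)phenyl]pentanedioate (diastereomer mixture)
Conditions: piperidine (cat.), EtOH, rt
Reagents that add atoms: none
Why: Tandem Knoevenagel condensation–Michael addition with two equivalents of acetoacetate is the classical entry to 3-arylglutaric acids and tolerates the benzyl ether; the stereocentres formed here are erased in step 2.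

**Step 2**
Reactants: 3 diethyl 2,4-diacetyl-3-[4-(benzyloxy)phenyl]pentanedioate
Product: 4 3-[4-(benzyloxy)phenyl]pentanedioic acid
Conditions: KOH (50% aq.), EtOH, reflux; then HCl to pH 1
Reagents that add atoms: potassium hydroxide, [K+].[OH-]
Why: Hot concentrated alkali brings about a double retro-Claisen deacetylation and saponifies both esters, while the aryl benzyl ether is inert to base.

**Step 3**
Reactants: 4 3-[4-(benzyloxy)phenyl]pentanedioic acid
Product: 5 4-[4-(benzyloxy)phenyl]oxane-2,6-dione (3-arylglutaric anhydride)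
Conditions: Ac2O, reflux; crystallise from toluene
Reagents that add atoms: none
Why: Cyclodehydration of a glutaric acid with acetic anhydride gives the six-membered anhydride, an achiral compound with two enantiotopic carbonyl groups.

**Step 4**
Reactants: 5 4-[4-(benzyloxy)phenyl]oxane-2,6-dione
Product: 6 (3R)-3-[4-(benzyloxy)phenyl]-5-methoxy-5-oxopentanoic acid
Conditions: MeOH (10 equiv), N-[(8α,9S)-6'-methoxycinchonan-9-yl]-3,5-bis(trifluoromethyl)benzenesulfonamide (10 mol%), MTBE (0.02 M), −20 °C; recrystallise until chiral HPLC shows a single enantiomer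
Reagents that add atoms: methanol, CO
Why: Catalytic desymmetrising alcoholysis of a prochiral cyclic anhydride with a bifunctional cinchona sulfonamide: the quinuclidine nitrogen activates methanol as a general base while the sulfonamide N–H binds one of the two enantiotopic carbonyl groups, and this choice sets the only stereocentre (C4 of the target) as R.

**Step 5**
Reactants: 6 (3R)-3-[4-(benzyloxy)phenyl]-5-methoxy-5-oxopentanoic acid; 7 potassium methyl malonate (1.8 equiv)
Product: 9 dimethyl (3R)-3-[4-(benzyloxy)phenyl]-5-oxoheptanedioate, via acyl imidazolide 8 (not isolated)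
Conditions: CDI, THF, rt; then 7, MgCl2, Et3N, MeCN–THF, rt → 40 °C; 1 M HCl
Reagents that add atoms: 1,1'-carbonyldiimidazole, O=C(n1ccnc1)n1ccnc1 (imidazolyl group of 8 only)
Why: Masamune–Brooks homologation: the acyl imidazolide acylates the magnesium enolate of the malonate half-ester and loss of CO2 gives the β-keto ester under nearly neutral conditions that neither touch the stereocentre nor trigger Dieckmann closure onto the second ester.

**Step 6**
Reactants: 9 dimethyl (3R)-3-[4-(benzyloxy)phenyl]-5-oxoheptanedioate
Product: 10 methyl (3S,4Z)-3-[4-(benzyloxy)phenyl]-7-methoxy-5,7-bis[(trimethylsilyl)oxy]hepta-4,6-dienoate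
Conditions: TMSOTf (2.3 equiv), Et3N (2.8 equiv), Et2O, 0 °C → rt; decant, pentane, filter, concentrate; used crude
Reagents that add atoms: trimethylsilyl trifluoromethanesulfonate, C[Si](C)(C)OS(=O)(=O)C(F)(F)F
Why: Soft enolisation with silyl triflate and a tertiary amine, the known one-pot conversion of 1,3-dicarbonyl compounds into 1,3-bis(silyloxy)dienes, replaces the usual LDA/TMSCl second stage because LDA would also deprotonate the isolated methyl ester, whereas TMSOTf silylates the far more Lewis-basic vinylogous carbonate carbonyl first and Et3N then removes only the γ-hydrogen to give the less crowded (4Z) enol ether (same spatial arrangement at the stereocentre, descriptor S by priority change).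

**Step 7**
Reactants: 11 but-2-ynoic acid
Product: 12 N-methoxy-N-methylbut-2-ynamide
Conditions: MeNH(OMe)·HCl, EDC·HCl, N-methylmorpholine, CH2Cl2, 0 °C → rt
Reagents that add atoms: N,O-dimethylhydroxylamine hydrochloride, CNOC.Cl
Why: Carbodiimide amidation gives the Weinreb amide, an acyl donor much less prone to conjugate addition than but-2-ynoyl chloride.

**Step 8**
Reactants: 13 2,2,6-trimethyl-4H-1,3-dioxin-4-one (2 equiv); 12 N-methoxy-N-methylbut-2-ynamide
Product: 16 2,2-dimethyl-6-(2-oxopent-3-yn-1-yl)-4H-1,3-dioxin-4-one, via lithium dienolate 14 (not isolated), via tetrahedral lithium adduct 15 (not isolated)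
Conditions: LiHMDS (2 equiv), THF, −78 °C; 12, −78 → −40 °C; inverse quench into cold 1 M HCl
Reagents that add atoms: lithium hexamethyldisilazide, [Li+].C[Si](C)(C)[N-][Si](C)(C)C (lithium of 14 and 15 only)
Why: Weinreb ketone synthesis with the γ-selective dioxinone dienolate: adduct 15 keeps the carbonyl masked until the cold acidic quench, so the CH-acidic product cannot quench the dienolate, the free ynone meets no nucleophile, and the released amine is protonated before it can add to the triple bond.

**Step 9**
Reactants: 10 methyl (3S,4Z)-3-[4-(benzyloxy)phenyl]-7-methoxy-5,7-bis[(trimethylsilyl)oxy]hepta-4,6-dienoate; 16 2,2-dimethyl-6-(2-oxopent-3-yn-1-yl)-4H-1,3-dioxin-4-one (1.5 equiv)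
Product: 19 (4R)-4-[4-(benzyloxy)phenyl]-6-[2-(2,2-dimethyl-4-oxo-4H-1,3-dioxin-6-yl)acetyl]-7-hydroxy-5-methyl-3,4-dihydro-2H-chromen-2-one, via cyclohexadiene cycloadduct 17 (not isolated), via resorcinol methyl ester 18 (not isolated)
Conditions: PhMe (1 M), Ar, 65 °C; then CH2Cl2, TFA (10 vol%), H2O (3 equiv), 0 °C → rt
Reagents that add atoms: none
Why: Diels–Alder benzannulation of a 1-methoxy-1,3-bis(silyloxy)diene with an acetylenic ketone, the known route to resorcinols: the diene terminus that becomes C4a carries the largest HOMO coefficient and the methyl-bearing β-carbon of 16 the largest LUMO coefficient, so a strongly asynchronous [4+2] addition (in the stepwise limit a vinylogous Mukaiyama–Michael addition followed by closure of the allenolate on the ketene-acetal carbon, with the same outcome) forms C4a–C5 and C6–C7 and closes the carbocycle as the cyclohexa-1,4-diene 17. Acid then removes both silyl groups, the C7 hemiketal expels methanol and the resulting dienone tautomerises with loss of the C4a hydrogen, which makes the ring of 18 aromatic and erases the two transient ring stereocentres, so that the step leaves no new stereocentre to control. The C8a hydroxyl, the only one ortho to the side chain, attacks the methyl ester in a 6-exo-trig addition–elimination (O1–C2) that is driven forward by the crowding between the C5 methyl and the C4 aryl group, as in a trimethyl lock. The step needs regioselectivity, which the matched push–pull polarisation of the two partners secures, site selectivity for the triple bond over the electron-richer dioxinone C=C, which the lower LUMO of the ynone secures, and a bath temperature well under the roughly 100 °C at which the dioxinone begins to lose acetone. The (4Z) geometry of 10 turns the bulky CH(Ar)CH2CO2Me group to the outside of the s-cis diene, which leaves the terminus open to the linear alkyne and rules out a 1,5-hydrogen shift. C4 lies outside the reacting π-system and bears no acidic hydrogen, so the configuration set in step 4 is carried through unchanged.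

**Step 10**
Reactants: 19 (4R)-4-[4-(benzyloxy)phenyl]-6-[2-(2,2-dimethyl-4-oxo-4H-1,3-dioxin-6-yl)acetyl]-7-hydroxy-5-methyl-3,4-dihydro-2H-chromen-2-one
Product: 21 (4R)-4-[4-(benzyloxy)phenyl]-7-hydroxy-6-(4-hydroxy-2-oxo-2H-pyran-6-yl)-5-methyl-3,4-dihydro-2H-chromen-2-one, via acylketene 20 (not isolated)
Conditions: PhMe (0.01 M), reflux (110 °C)
Reagents that add atoms: none
Why: Retro-[4+2] loss of acetone from the dioxinone gives the acylketene, which is captured by the enol oxygen of the neighbouring aryl ketone in a six-membered closure, the standard route from 6-(2-oxoalkyl)dioxinones to 6-substituted 4-hydroxy-2-pyranones; high dilution keeps the C7 phenol from intermolecular capture.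

**Step 11**
Reactants: 21 (4R)-4-[4-(benzyloxy)phenyl]-7-hydroxy-6-(4-hydroxy-2-oxo-2H-pyran-6-yl)-5-methyl-3,4-dihydro-2H-chromen-2-one
Product: 22 (4R)-4-[4-(benzyloxy)phenyl]-7-hydroxy-6-(4-methoxy-2-oxo-2H-pyran-6-yl)-5-methyl-3,4-dihydro-2H-chromen-2-one
Conditions: Me2SO4 (1.05 equiv), K2CO3 (1.05 equiv), dry acetone, rt
Reagents that add atoms: dimethyl sulfate, COS(=O)(=O)OC
Why: Chemoselective O-alkylation: the vinylogous acid of the 4-hydroxy-2-pyranone (pKa about 5) is several units more acidic than the C7 phenol, so one equivalent each of carbonate and dimethyl sulfate should methylate only that oxygen, and these conditions are known to favour the 4-methoxy-2-pyranone over the 2-methoxy-4-pyranone isomer.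

**Step 12**
Reactants: 22 (4R)-4-[4-(benzyloxy)phenyl]-7-hydroxy-6-(4-methoxy-2-oxo-2H-pyran-6-yl)-5-methyl-3,4-dihydro-2H-chromen-2-one
Product: 23 (4R)-7-hydroxy-4-(4-hydroxyphenyl)-6-(4-methoxy-2-oxo-2H-pyran-6-yl)-5-methyl-3,4-dihydro-2H-chromen-2-one (CNP0207475.1)
Conditions: H2 (1 atm), 10% Pd/C, EtOAc–THF, rt; stop after one equivalent of H2
Reagents that add atoms: none
Why: Hydrogenolysis of the aryl benzyl ether at atmospheric pressure: the lactone C–O bond belongs to an aryl ester and is not benzylic, C4 bears only C–C bonds, and the push–pull 4-methoxy-2-pyranone is reduced much more slowly.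

**Compound list**
1 | 4-(benzyloxy)benzaldehyde | O=Cc1ccc(OCc2ccccc2)cc1 | starting material
2 | ethyl acetoacetate | CCOC(=O)CC(C)=O | starting material
3 | diethyl 2,4-diacetyl-3-[4-(benzyloxy)phenyl]pentanedioate | CCOC(=O)C(C(C)=O)C(c1ccc(OCc2ccccc2)cc1)C(C(C)=O)C(=O)OCC | intermediate
4 | 3-[4-(benzyloxy)phenyl]pentanedioic acid | OC(=O)CC(c1ccc(OCc2ccccc2)cc1)CC(=O)O | intermediate
5 | 4-[4-(benzyloxy)phenyl]oxane-2,6-dione | O=C1CC(c2ccc(OCc3ccccc3)cc2)CC(=O)O1 | intermediate
6 | (3R)-3-[4-(benzyloxy)phenyl]-5-methoxy-5-oxopentanoic acid | OC(=O)C[C@@H](c1ccc(OCc2ccccc2)cc1)CC(=O)OC | intermediate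
7 | potassium methyl malonate | COC(=O)CC(=O)[O-].[K+] | starting material
8 | methyl (3R)-3-[4-(benzyloxy)phenyl]-5-(1H-imidazol-1-yl)-5-oxopentanoate | O=C(C[C@@H](c1ccc(OCc2ccccc2)cc1)CC(=O)OC)n1ccnc1 | intermediate (not isolated)
9 | dimethyl (3R)-3-[4-(benzyloxy)phenyl]-5-oxoheptanedioate | COC(=O)CC(=O)C[C@@H](c1ccc(OCc2ccccc2)cc1)CC(=O)OC | intermediate
10 | methyl (3S,4Z)-3-[4-(benzyloxy)phenyl]-7-methoxy-5,7-bis[(trimethylsilyl)oxy]hepta-4,6-dienoate | COC(O[Si](C)(C)C)=C/C(O[Si](C)(C)C)=C/[C@@H](c1ccc(OCc2ccccc2)cc1)CC(=O)OC | intermediate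
11 | but-2-ynoic acid | CC#CC(=O)O | starting material
12 | N-methoxy-N-methylbut-2-ynamide | CC#CC(=O)N(C)OC | intermediate
13 | 2,2,6-trimethyl-4H-1,3-dioxin-4-one | CC1=CC(=O)OC(C)(C)O1 | starting material
14 | lithium 2,2-dimethyl-6-methylidene-6H-1,3-dioxin-4-olate | [Li+].C=C1C=C([O-])OC(C)(C)O1 | intermediate (not isolated)
15 | lithium alkoxide from addition of 14 to the carbonyl group of 12 | [Li+].CC#CC([O-])(CC1=CC(=O)OC(C)(C)O1)N(C)OC | intermediate (not isolated)
16 | 2,2-dimethyl-6-(2-oxopent-3-yn-1-yl)-4H-1,3-dioxin-4-one | CC#CC(=O)CC1=CC(=O)OC(C)(C)O1 | intermediate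
17 | cyclohexa-1,4-diene cycloadduct: C7 bears OMe and OTMS, C8a bears OTMS, C4a is sp3; side-chain centre S, ring centres as a mixture | COC1(O[Si](C)(C)C)C=C(O[Si](C)(C)C)C(C(C)=C1C(=O)CC1=CC(=O)OC(C)(C)O1)[C@@H](c1ccc(OCc2ccccc2)cc1)CC(=O)OC | intermediate (not isolated)
18 | methyl (3R)-3-[4-(benzyloxy)phenyl]-3-{3-[2-(2,2-dimethyl-4-oxo-4H-1,3-dioxin-6-yl)acetyl]-4,6-dihydroxy-2-methylphenyl}propanoate | CC1(C)OC(CC(=O)c2c(O)cc(O)c(c2C)[C@@H](c2ccc(OCc3ccccc3)cc2)CC(=O)OC)=CC(=O)O1 | intermediate (not isolated)
19 | (4R)-4-[4-(benzyloxy)phenyl]-6-[2-(2,2-dimethyl-4-oxo-4H-1,3-dioxin-6-yl)acetyl]-7-hydroxy-5-methyl-3,4-dihydro-2H-chromen-2-one | CC1(C)OC(CC(=O)c2c(O)cc3c(c2C)[C@@H](c2ccc(OCc4ccccc4)cc2)CC(=O)O3)=CC(=O)O1 | intermediate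
20 | acylketene: 5-{(4R)-4-[4-(benzyloxy)phenyl]-7-hydroxy-5-methyl-2-oxochroman-6-yl}-3,5-dioxopent-1-en-1-one | O=C=CC(=O)CC(=O)c1c(O)cc2c(c1C)[C@@H](c1ccc(OCc3ccccc3)cc1)CC(=O)O2 | intermediate (not isolated)
21 | (4R)-4-[4-(benzyloxy)phenyl]-7-hydroxy-6-(4-hydroxy-2-oxo-2H-pyran-6-yl)-5-methyl-3,4-dihydro-2H-chromen-2-one | Oc1cc(-c2c(O)cc3c(c2C)[C@@H](c2ccc(OCc4ccccc4)cc2)CC(=O)O3)oc(=O)c1 | intermediate
22 | (4R)-4-[4-(benzyloxy)phenyl]-7-hydroxy-6-(4-methoxy-2-oxo-2H-pyran-6-yl)-5-methyl-3,4-dihydro-2H-chromen-2-one | COc1cc(-c2c(O)cc3c(c2C)[C@@H](c2ccc(OCc4ccccc4)cc2)CC(=O)O3)oc(=O)c1 | intermediate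
23 | (4R)-7-hydroxy-4-(4-hydroxyphenyl)-6-(4-methoxy-2-oxo-2H-pyran-6-yl)-5-methyl-3,4-dihydro-2H-chromen-2-one | COc1cc(-c2c(O)cc3c(c2C)[C@@H](c2ccc(O)cc2)CC(=O)O3)oc(=O)c1 | target

**Total step count:** 12. **Longest linear sequence:** 10 (steps 1–6 and 9–12); steps 7–8 form the side branch.

**Steps most likely to fail**

Step 9. The cycloaddition may be too slow at a temperature the dioxinone tolerates, because a secondary alkyl group on the diene terminus meets an internal alkyne. The CH-acidic methylene of 16 may also pass a proton or take a silyl group from the ketene acetal faster than the ring forms.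
- The fallback sets out from 10 and uses commercially available pent-3-yn-2-one (CC#CC(C)=O). This dienophile has neither a thermal ceiling nor a 1,3-dicarbonyl-type methylene, so toluene or xylene at 110–130 °C can be used.
- The same acid treatment should give (4R)-6-acetyl-4-[4-(benzyloxy)phenyl]-7-hydroxy-5-methyl-3,4-dihydro-2H-chromen-2-one F1.
- TMSOTf/Et3N (CH2Cl2, 0 °C) converts the acetyl group into its silyl enol ether and caps the C7 phenol, giving (4R)-4-[4-(benzyloxy)phenyl]-5-methyl-7-[(trimethylsilyl)oxy]-6-{1-[(trimethylsilyl)oxy]ethenyl}-3,4-dihydro-2H-chromen-2-one F2.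
- Malonyl dichloride (O=C(Cl)CC(=O)Cl, Et2O, −78 °C → rt) acylates the enol ether at carbon and closes the ring through the enol oxygen. This is a known one-step synthesis of 6-substituted 4-hydroxy-2-pyranones.
- Aqueous work-up frees the phenol, and the route is rejoined at 21.

Step 6. The second silylation may stall, the pendant ester may be silylated in competition, the enol ether geometry may be poorly controlled, or the diene may hydrolyse on handling.
- The fallback sets out from 9 and masks the pendant ester instead of sparing it.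
- TMSCl/Et3N (hexane, rt) gives dimethyl (5R)-5-[4-(benzyloxy)phenyl]-3-[(trimethylsilyl)oxy]hept-2-enedioate F3.
- LDA (2.2 equiv, THF, −78 °C) followed by TMSCl (2.5 equiv) deprotonates both the γ-position and the isolated ester, giving 1-(benzyloxy)-4-[(3R,4Z)-1,7-dimethoxy-1,5,7-tris[(trimethylsilyl)oxy]hepta-1,4,6-trien-3-yl]benzene F4.
- F4 is taken into the cycloaddition with 16. The isolated ketene acetal is a spectator there, and the acid stage returns it to the methyl ester before lactonisation.
- The route is rejoined at 19.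

Step 8. The dienolate may add in conjugate fashion to the alkynyl amide, the adduct may collapse early so that the product quenches the dienolate, or the liberated amine may add to the triple bond during the quench.
- The fallback sets out from 13 and changes the oxidation level of the electrophile.
- Dienolate 14 adds through its γ-carbon to but-2-ynal (CC#CC=O, THF, −78 °C, vinylogous aldol addition) to give racemic 6-(2-hydroxypent-3-yn-1-yl)-2,2-dimethyl-4H-1,3-dioxin-4-one F5.
- The propargylic alcohol is oxidised with MnO2 (CH2Cl2, rt) or Dess–Martin periodinane.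
- The route is rejoined at 16.

**Further compounds**
F1 | step 9 | (4R)-6-acetyl-4-[4-(benzyloxy)phenyl]-7-hydroxy-5-methyl-3,4-dihydro-2H-chromen-2-one | CC(=O)c1c(O)cc2c(c1C)[C@@H](c1ccc(OCc3ccccc3)cc1)CC(=O)O2
F2 | step 9 | (4R)-4-[4-(benzyloxy)phenyl]-5-methyl-7-[(trimethylsilyl)oxy]-6-{1-[(trimethylsilyl)oxy]ethenyl}-3,4-dihydro-2H-chromen-2-one | C=C(O[Si](C)(C)C)c1c(O[Si](C)(C)C)cc2c(c1C)[C@@H](c1ccc(OCc3ccccc3)cc1)CC(=O)O2
F3 | step 6 | dimethyl (5R)-5-[4-(benzyloxy)phenyl]-3-[(trimethylsilyl)oxy]hept-2-enedioate | COC(=O)C=C(O[Si](C)(C)C)C[C@@H](c1ccc(OCc2ccccc2)cc1)CC(=O)OC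
F4 | step 6 | 1-(benzyloxy)-4-[(3R,4Z)-1,7-dimethoxy-1,5,7-tris[(trimethylsilyl)oxy]hepta-1,4,6-trien-3-yl]benzene | COC(O[Si](C)(C)C)=C/C(O[Si](C)(C)C)=C/[C@@H](c1ccc(OCc2ccccc2)cc1)C=C(OC)O[Si](C)(C)C
F5 | step 8 | 6-(2-hydroxypent-3-yn-1-yl)-2,2-dimethyl-4H-1,3-dioxin-4-one (racemic) | CC#CC(O)CC1=CC(=O)OC(C)(C)O1
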